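The two ring A prenyl bonds, C6–C1'' and C8–C1'', are the disconnection on which the route rests. C6 is flanked by the C5 oxygen and C8 by ring oxygen O1 (at C8a). Once ring C is opened to the acetophenone, these two oxygens become the equivalent hydroxyls on either side of the acetyl group. The precursor is therefore the symmetric 4-O-MOM acetophenone carrying a 1,1-dimethylallyl ether on each of them. Heating triggers a double aromatic Claisen rearrangement that hands both allyl units to the only free ortho carbons as normal prenyl groups in one operation. Ring C and the C2 stereocentre follow by chromone formation and asymmetric rhodium-catalysed arylation.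

Key step: step 4

Remark: atom labels (O1, C2, C5–C8, C8a) are those of the chroman-4-one core, prenyl means 3-methylbut-2-en-1-yl, and the stereocentre of the target is read from the SMILES as (2S).

Step 1
Reactants: 1 2,4,6-trihydroxyacetophenone
Product: 2 2,6-dihydroxy-4-(methoxymethoxy)acetophenone
Conditions: MOMCl (1.05 equiv), iPr2NEt (1.2 equiv), THF, 0 °C
Reagents that add atoms: chloromethyl methyl ether, COCCl
Why: Williamson-type O-alkylation in which the 4-hydroxyl, the most acidic one (para to the acetyl group) and the only one not flanked by and hydrogen-bonded to the carbonyl group, should be etherified selectively by one equivalent of MOMCl under a mild amine base.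

Step 2
Reactants: 2 2,6-dihydroxy-4-(methoxymethoxy)acetophenone; 3 3-chloro-3-methylbut-1-yne
Product: 5 4-(methoxymethoxy)-2,6-bis(2-methylbut-3-yn-2-yloxy)acetophenone, via monoether 4 (not isolated)
Conditions: 3 (4 equiv), DBU (4.5 equiv), CuCl2·2H2O (5 mol%), MeCN, 0 → 40 °C
Reagents that add atoms: none
Why: Copper-catalysed O-propargylation of phenols with a tertiary propargylic chloride, in which copper activates the terminal alkyne of 3 so that chloride ionises and the propargyl/allenyl cation equivalent is captured at oxygen on its tertiary carbon; full deprotonation by the amidine base removes the O–H···O=C chelate, so with excess 3 the second hydroxyl of 4 should also react.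

Step 3
Reactants: 5 4-(methoxymethoxy)-2,6-bis(2-methylbut-3-yn-2-yloxy)acetophenone
Product: 7 4-(methoxymethoxy)-2,6-bis(2-methylbut-3-en-2-yloxy)acetophenone, via half-reduced diether 6 (not isolated)
Conditions: H2 (1 atm), Pd/CaCO3 poisoned with Pb(OAc)2, quinoline, EtOAc, rt; concentrate below 30 °C
Reagents that add atoms: none
Why: Lindlar-type semihydrogenation, in which the poisoned palladium surface reduces both terminal alkynes to vinyl groups and stops there while the ketone, the MOM acetal and the aryl ethers are inert; the cold work-up keeps the tertiary allyl ethers from rearranging early.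

Step 4
Reactants: 7 4-(methoxymethoxy)-2,6-bis(2-methylbut-3-en-2-yloxy)acetophenone
Product: 11 2,6-dihydroxy-4-(methoxymethoxy)-3,5-bis(3-methylbut-2-enyl)acetophenone, via first cyclohexadienone 8 (not isolated), via monoprenyl phenol 9 (not isolated), via second cyclohexadienone 10 (not isolated)
Conditions: PhNEt2 (degassed), 130 °C, Ar
Reagents that add atoms: none
Why: Each tertiary allyl aryl ether undergoes a concerted, chair-like [3,3]-sigmatropic shift in which the O–C(CH3)2 bond breaks while the terminal CH2 bonds to the neighbouring ring carbon, and the cyclohexadienone so formed (8, then 10) enolises to the hydrogen-bonded phenol (9, then 11). This is the thermal aromatic Claisen rearrangement of aryl 1,1-dimethylallyl ethers to ortho-prenylphenols, run twice in the same flask. No ring is closed and no stereocentre is created, so only the site of attachment and the sense of the allyl unit need control. Both are fixed by the substrate: the acetyl group occupies the second ortho position of each ether, so O2 can deliver only to C3 and O6 only to C5, and the single allyl inversion turns the branched ether into the linear 3-methylbut-2-enyl chain. The gem-dimethyl group weakens the O–C bond so that the shift should run near 130 °C, and the amine solvent buffers traces of acid that could cyclise the new phenols onto the prenyl double bonds.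

Step 5
Reactants: 11 2,6-dihydroxy-4-(methoxymethoxy)-3,5-bis(3-methylbut-2-enyl)acetophenone
Product: 12 2-hydroxy-4,6-bis(methoxymethoxy)-3,5-bis(3-methylbut-2-enyl)acetophenone
Conditions: MOMCl (1.3 equiv), iPr2NEt (2 equiv), CH2Cl2, 0 °C → rt
Reagents that add atoms: chloromethyl methyl ether, COCCl
Why: Williamson-type O-alkylation in which only one of the two equivalent ortho hydroxyls is chelated to the carbonyl at a time, so the first reacts readily and the survivor, then locked in a strong hydrogen bond, should resist further etherification under amine base.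

Step 6
Reactants: 12 2-hydroxy-4,6-bis(methoxymethoxy)-3,5-bis(3-methylbut-2-enyl)acetophenone
Product: 15 5,7-bis(methoxymethoxy)-6,8-bis(3-methylbut-2-enyl)-4H-chromen-4-one, via enaminone 13 (not isolated), via aminal 14 (not isolated)
Conditions: Me2NCH(OMe)2 (3 equiv), PhMe, 95 °C; evaporate; then AcOH, PhMe, 60 °C
Reagents that add atoms: N,N-dimethylformamide dimethyl acetal, COC(OC)N(C)C
Why: Enaminone route to chromones, in which condensation of the acetyl CH3 with the formamide acetal gives vinylogous amide 13, and the weak acid then promotes 6-endo-trig oxa-Michael addition of the phenol to aminal 14 and loss of dimethylamine to the pyranone, conditions that aryl MOM ethers and prenyl groups should survive.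

Step 7
Reactants: 16 4-bromophenol; 3 3-chloro-3-methylbut-1-yne
Product: 17 1-bromo-4-(2-methylbut-3-yn-2-yloxy)benzene
Conditions: 3 (1.5 equiv), DBU (1.7 equiv), CuCl2·2H2O (1 mol%), MeCN, 0 °C → rt
Reagents that add atoms: none
Why: The same copper-catalysed O-propargylation of a phenoxide with the tertiary propargylic chloride as in step 2, here on an unhindered, unchelated phenol.

Step 8
Reactants: 17 1-bromo-4-(2-methylbut-3-yn-2-yloxy)benzene
Product: 21 6-bromo-2,2-dimethyl-2H-chromene, via allenyl dienone 18 (not isolated), via allenylphenol 19 (not isolated), via quinone methide 20 (not isolated)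
Conditions: PhNEt2, 190 °C, Ar
Reagents that add atoms: none
Why: Thermal propargyl Claisen cascade, in which a [3,3] shift to allenyl dienone 18, enolisation to 19, a [1,5]-hydrogen shift to ortho-quinone methide 20 and oxa-6π electrocyclisation close the 2,2-dimethylpyran ring; the two ortho positions are equivalent and bromine sits para to oxygen, which places it at C6.

Step 9
Reactants: 21 6-bromo-2,2-dimethyl-2H-chromene
Product: 24 (2,2-dimethyl-2H-chromen-6-yl)boronic acid, via aryllithium 22 (not isolated), via lithium borate 23 (not isolated)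
Conditions: n-BuLi, THF, −78 °C; B(OiPr)3, −78 °C → rt; 1 M aq. HCl, 0 °C
Reagents that add atoms: triisopropyl borate, CC(C)OB(OC(C)C)OC(C)C; water, O
Why: Bromine–lithium exchange followed by electrophilic borylation and hydrolysis of the borate, a sequence in which the chromene carries no acidic or electrophilic site that competes at −78 °C.

Step 10
Reactants: 15 5,7-bis(methoxymethoxy)-6,8-bis(3-methylbut-2-enyl)-4H-chromen-4-one; 24 (2,2-dimethyl-2H-chromen-6-yl)boronic acid
Product: 25 (2S)-2-(2,2-dimethyl-2H-chromen-6-yl)-5,7-bis(methoxymethoxy)-6,8-bis(3-methylbut-2-enyl)chroman-4-one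
Conditions: 24 (2.5 equiv), [RhCl(C2H4)2]2 (2.5 mol%), (S,S)-2,5-diphenylbicyclo[2.2.2]octa-2,5-diene (5.5 mol%), KOH (10 mol%), dioxane/H2O 10:1, 40 °C
Reagents that add atoms: none
Why: Rhodium-catalysed asymmetric conjugate addition of an arylboronic acid to an enone (Hayashi–Miyaura reaction), in which the aryl group passes from boron to rhodium, the chromone C2=C3 bond inserts on the face left open by the C2-symmetric chiral diene and the enolate is protonated by water, so the C2 stereocentre is set under catalyst control; the (S,S)-ligand is expected by analogy with cyclic enones to give (2S) (to be confirmed by chiroptical comparison, with the antipodal ligand as the remedy), the ethylene precursor leaves no achiral diene on rhodium, and the small base charge limits ring opening of the product.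

Step 11
Reactants: 25 (2S)-2-(2,2-dimethyl-2H-chromen-6-yl)-5,7-bis(methoxymethoxy)-6,8-bis(3-methylbut-2-enyl)chroman-4-one
Product: 27 (2S)-2-(2,2-dimethyl-2H-chromen-6-yl)-5,7-dihydroxy-6,8-bis(3-methylbut-2-enyl)chroman-4-one (CNP0188949.1), via monoether 26 (not isolated)
Conditions: HCl (1.25 M in MeOH), 0 °C → rt
Reagents that add atoms: none
Why: Acid-catalysed acetal exchange with methanol should free both phenols as dimethoxymethane, the carbonyl-assisted O5 ether first (26); without base C2 is not exposed to retro-oxa-Michael opening, and dilute acid at low temperature should keep the prenyl groups from cyclising onto the hydroxyls and leave the chromene intact.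

Compound list
1 | 2,4,6-trihydroxyacetophenone | CC(=O)c1c(O)cc(O)cc1O | starting material
2 | 2,6-dihydroxy-4-(methoxymethoxy)acetophenone | CC(=O)c1c(O)cc(OCOC)cc1O | intermediate
3 | 3-chloro-3-methylbut-1-yne | CC(C)(Cl)C#C | starting material
4 | 2-hydroxy-4-(methoxymethoxy)-6-(2-methylbut-3-yn-2-yloxy)acetophenone (monoether, not isolated) | CC(=O)c1c(O)cc(OCOC)cc1OC(C)(C)C#C | intermediate
5 | 4-(methoxymethoxy)-2,6-bis(2-methylbut-3-yn-2-yloxy)acetophenone | CC(=O)c1c(OC(C)(C)C#C)cc(OCOC)cc1OC(C)(C)C#C | intermediate
6 | 4-(methoxymethoxy)-2-(2-methylbut-3-en-2-yloxy)-6-(2-methylbut-3-yn-2-yloxy)acetophenone (half-reduced diether, not isolated) | CC(=O)c1c(OC(C)(C)C=C)cc(OCOC)cc1OC(C)(C)C#C | intermediate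
7 | 4-(methoxymethoxy)-2,6-bis(2-methylbut-3-en-2-yloxy)acetophenone (key-step precursor) | CC(=O)c1c(OC(C)(C)C=C)cc(OCOC)cc1OC(C)(C)C=C | intermediate
8 | 2-acetyl-5-(methoxymethoxy)-3-(2-methylbut-3-en-2-yloxy)-6-(3-methylbut-2-enyl)cyclohexa-2,4-dien-1-one (first cyclohexadienone, not isolated) | CC(=O)C1=C(OC(C)(C)C=C)C=C(OCOC)C(CC=C(C)C)C1=O | intermediate
9 | 2-hydroxy-4-(methoxymethoxy)-6-(2-methylbut-3-en-2-yloxy)-3-(3-methylbut-2-enyl)acetophenone (monoprenyl phenol, not isolated) | CC(=O)c1c(O)c(CC=C(C)C)c(OCOC)cc1OC(C)(C)C=C | intermediate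
10 | 2-acetyl-3-hydroxy-5-(methoxymethoxy)-4,6-bis(3-methylbut-2-enyl)cyclohexa-2,4-dien-1-one (second cyclohexadienone, not isolated) | CC(=O)C1=C(O)C(CC=C(C)C)=C(OCOC)C(CC=C(C)C)C1=O | intermediate
11 | 2,6-dihydroxy-4-(methoxymethoxy)-3,5-bis(3-methylbut-2-enyl)acetophenone (key-step product) | CC(=O)c1c(O)c(CC=C(C)C)c(OCOC)c(CC=C(C)C)c1O | intermediate
12 | 2-hydroxy-4,6-bis(methoxymethoxy)-3,5-bis(3-methylbut-2-enyl)acetophenone | CC(=O)c1c(O)c(CC=C(C)C)c(OCOC)c(CC=C(C)C)c1OCOC | intermediate
13 | (E)-3-(dimethylamino)-1-[2-hydroxy-4,6-bis(methoxymethoxy)-3,5-bis(3-methylbut-2-enyl)phenyl]prop-2-en-1-one (enaminone, not isolated) | CN(C)/C=C/C(=O)c1c(O)c(CC=C(C)C)c(OCOC)c(CC=C(C)C)c1OCOC | intermediate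
14 | 2-(dimethylamino)-5,7-bis(methoxymethoxy)-6,8-bis(3-methylbut-2-enyl)chroman-4-one (aminal, not isolated) | CN(C)C1CC(=O)c2c(OCOC)c(CC=C(C)C)c(OCOC)c(CC=C(C)C)c2O1 | intermediate
15 | 5,7-bis(methoxymethoxy)-6,8-bis(3-methylbut-2-enyl)-4H-chromen-4-one | O=c1ccoc2c(CC=C(C)C)c(OCOC)c(CC=C(C)C)c(OCOC)c12 | intermediate
16 | 4-bromophenol | Oc1ccc(Br)cc1 | starting material
17 | 1-bromo-4-(2-methylbut-3-yn-2-yloxy)benzene | C#CC(C)(C)Oc1ccc(Br)cc1 | intermediate
18 | 4-bromo-6-(3-methylbuta-1,2-dien-1-yl)cyclohexa-2,4-dien-1-one (allenyl dienone, not isolated) | O=C1C=CC(Br)=CC1C=C=C(C)C | intermediate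
19 | 4-bromo-2-(3-methylbuta-1,2-dien-1-yl)phenol (allenylphenol, not isolated) | Oc1ccc(Br)cc1C=C=C(C)C | intermediate
20 | 4-bromo-6-(3-methylbut-2-en-1-ylidene)cyclohexa-2,4-dien-1-one (quinone methide, not isolated) | O=C1C=CC(Br)=CC1=CC=C(C)C | intermediate
21 | 6-bromo-2,2-dimethyl-2H-chromene | CC1(C)C=Cc2cc(Br)ccc2O1 | intermediate
22 | (2,2-dimethyl-2H-chromen-6-yl)lithium (aryllithium, not isolated) | [Li]c1ccc2OC(C)(C)C=Cc2c1 | intermediate
23 | lithium (2,2-dimethyl-2H-chromen-6-yl)triisopropoxyborate (lithium borate, not isolated) | [Li+].CC(C)O[B-](OC(C)C)(OC(C)C)c1ccc2OC(C)(C)C=Cc2c1 | intermediate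
24 | (2,2-dimethyl-2H-chromen-6-yl)boronic acid | CC1(C)C=Cc2cc(B(O)O)ccc2O1 | intermediate
25 | (2S)-2-(2,2-dimethyl-2H-chromen-6-yl)-5,7-bis(methoxymethoxy)-6,8-bis(3-methylbut-2-enyl)chroman-4-one | CC(C)=CCc1c(OCOC)c(CC=C(C)C)c2c(c1OCOC)C(=O)C[C@@H](c1ccc3c(c1)C=CC(C)(C)O3)O2 | intermediate
26 | (2S)-2-(2,2-dimethyl-2H-chromen-6-yl)-5-hydroxy-7-(methoxymethoxy)-6,8-bis(3-methylbut-2-enyl)chroman-4-one (monoether, not isolated) | CC(C)=CCc1c(OCOC)c(CC=C(C)C)c2c(c1O)C(=O)C[C@@H](c1ccc3c(c1)C=CC(C)(C)O3)O2 | intermediate
27 | (2S)-2-(2,2-dimethyl-2H-chromen-6-yl)-5,7-dihydroxy-6,8-bis(3-methylbut-2-enyl)chroman-4-one (CNP0188949.1) | CC(C)=CCc1c(O)c(CC=C(C)C)c2c(c1O)C(=O)C[C@@H](c1ccc3c(c1)C=CC(C)(C)O3)O2 | target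

Total step count: 11 steps.
Longest linear sequence: 8 steps (steps 1–6, 10 and 11, from 2,4,6-trihydroxyacetophenone). The ring B branch (steps 7–9) joins at step 10.

Steps most likely to fail

Step 2. The second etherification may stall at monoether 4, because the remaining hydroxyl is hydrogen-bonded to the carbonyl and crowded by the first tertiary ether, while the chloride is consumed by base-induced elimination. The fallback sets out from 2 and comes back to the route at 9, and from there at 11. It brings in the two prenyl groups one after the other, so that every alkylation is done on a 2,6-dihydroxyacetophenone that still has one unchelated hydroxyl. Compound 2 would be mono-alkylated with one equivalent of 3 (CuCl2·2H2O, DBU, MeCN) to 4. Semihydrogenation over Pd/CaCO3 poisoned with Pb(OAc)2 would give 2-hydroxy-4-(methoxymethoxy)-6-(2-methylbut-3-en-2-yloxy)acetophenone F1. Heating F1 in PhNEt2 at 130 °C would give, by a single Claisen shift, 2,6-dihydroxy-4-(methoxymethoxy)-3-(3-methylbut-2-enyl)acetophenone F2. Its less hindered hydroxyl, the one remote from the prenyl group, would be propargylated in the same way to 2-hydroxy-4-(methoxymethoxy)-6-(2-methylbut-3-yn-2-yloxy)-3-(3-methylbut-2-enyl)acetophenone F3. Semihydrogenation of F3 gives 9, which on heating as in step 4 should give 11.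

Step 10. The electron-rich, doubly flanked chromone may insert too slowly, so that protodeboronation of the boronic acid outruns the addition, or base may open the product ring and erode the enantiomeric purity. The fallback sets out from 12 and 21 and comes back at 25; it builds ring C from a chalcone and obtains the single enantiomer by resolution. Bromide 21 would be lithiated (n-BuLi, THF, −78 °C) and formylated with DMF to 2,2-dimethyl-2H-chromene-6-carbaldehyde F4. Claisen–Schmidt condensation of 12 with F4 (KOH, EtOH, rt) would give (E)-3-(2,2-dimethyl-2H-chromen-6-yl)-1-[2-hydroxy-4,6-bis(methoxymethoxy)-3,5-bis(3-methylbut-2-enyl)phenyl]prop-2-en-1-one F5. Intramolecular oxa-Michael cyclisation (NaOAc, EtOH, reflux) would give racemic 2-(2,2-dimethyl-2H-chromen-6-yl)-5,7-bis(methoxymethoxy)-6,8-bis(3-methylbut-2-enyl)chroman-4-one F6. Preparative HPLC of F6 on a polysaccharide-based chiral stationary phase would deliver the (2S)-enantiomer 25.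

Step 4. The tertiary ethers may fragment with loss of isoprene, and the phenol freed by the first shift may cyclise onto its new prenyl double bond before the second shift is complete. The fallback sets out from 1 and comes back at 12; it replaces the rearrangement by direct C-alkylation. Treatment of 1 with prenyl bromide (2.2 equiv) in aqueous KOH at 0 °C would give, after chromatographic removal of mono-, O- and geminally alkylated material, 2,4,6-trihydroxy-3,5-bis(3-methylbut-2-enyl)acetophenone F7. MOMCl (2.2 equiv) and iPr2NEt in CH2Cl2 would then etherify the 4-hydroxyl and one ortho hydroxyl of F7, leaving the chelated one, to give 12.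

Further compounds
F1 | step 2 | 2-hydroxy-4-(methoxymethoxy)-6-(2-methylbut-3-en-2-yloxy)acetophenone | CC(=O)c1c(O)cc(OCOC)cc1OC(C)(C)C=C
F2 | step 2 | 2,6-dihydroxy-4-(methoxymethoxy)-3-(3-methylbut-2-enyl)acetophenone | CC(=O)c1c(O)cc(OCOC)c(CC=C(C)C)c1O
F3 | step 2 | 2-hydroxy-4-(methoxymethoxy)-6-(2-methylbut-3-yn-2-yloxy)-3-(3-methylbut-2-enyl)acetophenone | CC(=O)c1c(O)c(CC=C(C)C)c(OCOC)cc1OC(C)(C)C#C
F4 | step 10 | 2,2-dimethyl-2H-chromene-6-carbaldehyde | CC1(C)C=Cc2cc(C=O)ccc2O1
F5 | step 10 | (E)-3-(2,2-dimethyl-2H-chromen-6-yl)-1-[2-hydroxy-4,6-bis(methoxymethoxy)-3,5-bis(3-methylbut-2-enyl)phenyl]prop-2-en-1-one | O=C(/C=C/c1ccc2OC(C)(C)C=Cc2c1)c1c(O)c(CC=C(C)C)c(OCOC)c(CC=C(C)C)c1OCOC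
F6 | step 10 | racemic 2-(2,2-dimethyl-2H-chromen-6-yl)-5,7-bis(methoxymethoxy)-6,8-bis(3-methylbut-2-enyl)chroman-4-one | CC(C)=CCc1c(OCOC)c(CC=C(C)C)c2c(c1OCOC)C(=O)CC(c1ccc3c(c1)C=CC(C)(C)O3)O2
F7 | step 4 | 2,4,6-trihydroxy-3,5-bis(3-methylbut-2-enyl)acetophenone | CC(=O)c1c(O)c(CC=C(C)C)c(O)c(CC=C(C)C)c1O
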